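Slowness here looks like a machine with a fixed cycle time, not a stock draining away: Sunday's run climbs from 16% at 40.0 min to 61% at 150 min, and Wednesday's from 26% at 6.00 min to 53% at 15.0 min, both close to straight lines in time.

| flask | substrate | reagent | free catalyst | temperature | remark | time |
|---|---|---|---|---|---|---|
| Sunday's | 0.35 M | 1.65 M | 0.75 mM | 35 °C | run made earlier |  |
| Wednesday's | 1.3 M | 1.65 M | 0.75 mM | 80 °C | run made earlier |  |
| Saturday's | 1.5 M | 1.2 M | 0.75 mM | 35 °C | run made earlier |  |
| summer | 1.5 M | 1.65 M | 0.75 mM | 80 °C |  | 15 min |
| winter | 1.5 M | 3.00 M | 0.75 mM | 80 °C |  | 15 min |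
| dawn | 1.5 M | 1.65 M | 1.5 mM | 40 °C |  | 15 min |
| spring | 1.5 M | 1.65 M | 0.40 mM | 120 °C |  | 15 min |
| autumn | 0.50 M | 1.65 M | 0.75 mM | 100 °C |  | 15 min |
| noon | 1.5 M | 0.400 M | 0.75 mM | 95 °C |  | 15 min |

| run | time / min | product / % | substrate / % |
|---|---|---|---|
| Sunday's | 40.0 | 16 | 85 |
| Sunday's | 80.0 | 30 | 66 |
| Sunday's | 120 | 50 | 51 |
| Sunday's | 150 | 61 | 41 |
| Wednesday's | 1.33 | 7 | 97 |
| Wednesday's | 3.00 | 10 | 89 |
| Wednesday's | 6.00 | 26 | 76 |
| Wednesday's | 15.0 | 53 | 48 |
| Saturday's | 40.0 | 9 | 93 |
| Saturday's | 80.0 | 15 | 88 |
| Saturday's | 120 | 19 | 81 |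
| Saturday's | 150 | 21 | 78 |

(readings scatter by 2 percentage points)

* all flasks from highest to lowest amount of product, in percent of the substrate charged, at 15 min (summer / winter / dawn / spring / autumn / noon)
* the amount of product, in percent of the substrate charged of the flask you put first, at 15 min
* the amount of product, in percent of the substrate charged of the flask you put last, at 15 min

- no earlier run changes the charge of free catalyst; that part of a forecast is a guess

So I treat the catalyst as that machine, with its quick steps taken as steady: each catalyst goes round n times a minute (the turnover frequency). On average over the run, Saturday's last reading gives n = 2.80 min⁻¹ at 35 °C, and Wednesday's gives 61.2 min⁻¹ at 80 °C. The two runs differ in substrate and reagent as well as in temperature, so the activation energy of 62.0 kJ mol⁻¹ that this pair implies is a rough reading, which I carry to other temperatures.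

Now I fold the givens into one number, Θ = n·c(free catalyst)·t/c(substrate): the time allowed over the time the machine needs for the whole charge. Below one, I read Θ as the fraction converted. Above one the flask should be nearly finished, unless c(reagent)/c(substrate) caps it, since I take one reagent per substrate. Proportionality to catalyst is my guess, because no earlier run changes it.

For dawn, the charge number Θ is 0.0618. Summer and winter share 0.459. Noon has 1.09, but reagent is its limiting reagent, capping it at 26.7%. Spring has 2.10, and autumn has more, 4.28. I therefore commit to autumn nearly complete, then spring, summer level with winter, noon, and dawn near 6.18%.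

Was one number enough? Not quite. Sunday's thin substrate gives Θ = 0.900 with Saturday's n, yet it reads less, 61%. Near one, then, Θ says "far along", not how far. It also holds no reagent, so it cannot part summer from winter.

The forecast gives autumn > spring > winter > summer > noon > dawn, with 96% and 10%, and says “Catalyst first order is a guess”; unlike my tie, it sets winter at about 78 per cent and summer at about 49.

The flasks give autumn > spring > winter > summer > noon > dawn: autumn 99.7%, spring 89.8%, winter 50.5%, summer 48.7%, noon 26.1%, dawn 7.24%. In dawn at 7.39 min, catalyst intermediate A has a half-life of 1.3 s by its step with substrate, far shorter than the 140 min of substrate by that step. Catalyst intermediates B and C are then made as fast as they are used, at ratios 1.00 and 1.00.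

    substrate + catalyst intermediate A → catalyst intermediate B (k = 250 L mol⁻¹ min⁻¹, Ea = 56.0 kJ mol⁻¹)
    catalyst intermediate C → free catalyst + product (k = 220 min⁻¹, Ea = 69.0 kJ mol⁻¹)
    reagent + free catalyst → catalyst intermediate A (k = 250 L mol⁻¹ min⁻¹, Ea = 36.0 kJ mol⁻¹)
    reagent + catalyst intermediate B → spent catalyst (k = 0.0320 L mol⁻¹ min⁻¹, Ea = 81.0 kJ mol⁻¹)
    catalyst intermediate B → by-product + catalyst intermediate C (k = 340 min⁻¹, Ea = 73.0 kJ mol⁻¹)
    (constants at 80 °C)

In the neighbour of dawn with 0.0037 M of free catalyst, Θ scales to 0.152. That flask gives 17.6%.

(The earlier runs and the new flask are simulated with constants of no real substance, noise included.)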